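**Proposed synthesis of 4'-O-geranylisoliquiritigenin by de novo construction of ring A**

Ring A is cut across C1'–C2' and C5'–C6' into a C2'–C5' 1,1,3-trioxygenated butadiene (geranyl already on the future O4') and a terminal ynone supplying C6' and the acyl-bearing C1'.
This cut is possible because ring A is a resorcinol with the acyl carbon C1' ortho to the free 2'-OH and para to the 4'-O-geranyl ether, the pattern such a diene gives with an alkynyl ketone; the three phenols never need to be differentiated.
The diene is cut further at its enol-ether C–O bond (geraniol + an allenoate); the ynone at the carbinol–alkyne bond and the enone C=C (ring B aldehyde, a formylmethylene ylide, an ethynyl Grignard reagent).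
Forward: ring B is bought, the enynone arm is grown on it in four steps, the geranyloxy diene is made in two, ring A is formed last in the step that joins the halves, and fluoride then frees the 4-OH.
Stereochemistry: there are no stereocentres; the 2E geranyl alkene comes from geraniol and the E enone alkene from a stabilized-ylide Wittig reaction, and neither is touched afterwards.

Key step: step 7

Remark on the chemistry: the ketene acetal double bond of the silyloxy diene is expected as an E/Z mixture and is left unassigned, because that carbon becomes aromatic C2'. The propargylic carbinol and the cycloadduct ketal are racemic, and both centres are destroyed.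

**Step 1**
Reactants: 1 4-hydroxybenzaldehyde
Product: 2 4-(tert-butyldimethylsilyloxy)benzaldehyde
Conditions: TBSCl, imidazole, DMF, 0 °C to rt
Reagents that add atoms: tert-butyldimethylsilyl chloride, CC(C)(C)[Si](C)(C)Cl
Why: Imidazole-promoted O-silylation of a phenol is standard protection chemistry that leaves the aldehyde untouched, and the aryl silyl ether should tolerate the later Wittig, Grignard, MnO2 and cycloaddition conditions yet fall to fluoride.

**Step 2**
Reactants: 2 4-(tert-butyldimethylsilyloxy)benzaldehyde, 3 (triphenylphosphoranylidene)acetaldehyde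
Product: 4 (E)-3-[4-(tert-butyldimethylsilyloxy)phenyl]prop-2-enal
Conditions: toluene, 80 °C (about one equivalent of ylide)
Reagents that add atoms: none
Why: Wittig olefination with the carbonyl-stabilized formylmethylene ylide should give the E enal, and limiting the ylide keeps the product enal from being homologated a second time.

**Step 3**
Reactants: 4 (E)-3-[4-(tert-butyldimethylsilyloxy)phenyl]prop-2-enal, 5 ethynylmagnesium bromide
Product: 7 racemic (E)-1-[4-(tert-butyldimethylsilyloxy)phenyl]pent-1-en-4-yn-3-ol, via bromomagnesium alkoxide 6 (not isolated)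
Conditions: THF, −78 to 0 °C; then aq NH4Cl
Reagents that add atoms: none
Why: Grignard 1,2-addition of the hard alkynyl nucleophile to the enal carbonyl is expected without conjugate addition, the aryl silyl ether is inert at low temperature, and the new carbinol centre is formed without control as a racemate because it is oxidized away in step 4.

**Step 4**
Reactants: 7 racemic (E)-1-[4-(tert-butyldimethylsilyloxy)phenyl]pent-1-en-4-yn-3-ol
Product: 8 (E)-1-[4-(tert-butyldimethylsilyloxy)phenyl]pent-1-en-4-yn-3-one
Conditions: activated MnO2 (excess), CH2Cl2, rt; filter, keep cold, use soon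
Reagents that add atoms: none
Why: Activated MnO2 oxidation is selective for alcohols that are both allylic and propargylic and runs under neutral heterogeneous conditions, which should spare the silyl ether, the alkene geometry and the sensitive cross-conjugated ynone.

**Step 5**
Reactants: 9 geraniol, 10 ethyl buta-2,3-dienoate
Product: 11 ethyl (2E)-3-{[(2E)-3,7-dimethylocta-2,6-dien-1-yl]oxy}but-2-enoate
Conditions: DABCO (10 mol %), CH2Cl2, 0 °C to rt, slow addition of 10
Reagents that add atoms: none
Why: Tertiary-amine-catalysed oxa-Michael addition of a primary alcohol to the central carbon of an allenoate should give the conjugated E beta-alkoxy crotonate under near-neutral conditions, so neither transesterification nor allylic ionization of geraniol is expected, and any beta,gamma-unsaturated regioisomer would converge on the same dienolate in step 6.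

**Step 6**
Reactants: 11 ethyl (2E)-3-{[(2E)-3,7-dimethylocta-2,6-dien-1-yl]oxy}but-2-enoate
Product: 13 1-ethoxy-3-geranyloxy-1-trimethylsilyloxybuta-1,3-diene (ketene acetal geometry unassigned), via lithium dienolate 12 (not isolated)
Conditions: LiN(iPr)2, THF, −78 °C; Me3SiCl, −78 to 0 °C; evaporate, pentane, filter under argon, use at once
Reagents that add atoms: chlorotrimethylsilane, C[Si](C)(C)Cl
Why: Kinetic gamma-deprotonation of a beta-alkoxy crotonate by a lithium amide and O-silylation of the ester dienolate is the standard entry to 1-alkoxy-1-silyloxy-3-alkoxybutadienes (vinylketene acetals), and holding the dienolate at −78 °C with prompt trapping should suppress anion-accelerated [3,3] rearrangement of the allyl vinyl ether.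

**Step 7**
Reactants: 13 1-ethoxy-3-geranyloxy-1-trimethylsilyloxybuta-1,3-diene, 8 (E)-1-[4-(tert-butyldimethylsilyloxy)phenyl]pent-1-en-4-yn-3-one
Product: 16 4-O-(tert-butyldimethylsilyl)-4'-O-geranylisoliquiritigenin, via cyclohexa-1,4-diene ketal 14 (not isolated), via aryl trimethylsilyl ether 15 (not isolated)
Conditions: toluene, 0 °C to rt; then AcOH, THF–H2O, 0 °C
Reagents that add atoms: none
Why: The diene CH2 terminus (largest HOMO coefficient) attacks the unsubstituted alkyne carbon of the ynone (largest LUMO coefficient) and the ketene acetal carbon then bonds to the acyl-bearing alkyne carbon, either as an asynchronous Diels–Alder reaction or as a stepwise Mukaiyama–Michael addition and ring closure, so C5'–C6' and C1'–C2' form in one intermolecular [4+2] event that closes the six-membered carbocyclic ring A. The closest known reaction type is the Diels–Alder benzannulation of vinylketene acetals (1-alkoxy-1-silyloxy-3-alkoxybutadienes) with acetylenic ketones and esters, which gives 2-hydroxy-4-alkoxyaryl carbonyl compounds. Ketal 14 should aromatize by 1,4-elimination of ethanol, driven by aromaticity and by the hydrogen bond of the 2'-oxygen to the ketone, and the dilute acid then hydrolyses the aryl trimethylsilyl ether 15 while the bulkier aryl silyl ether and the geranyl ether remain. No stereocentre is created that survives: the ketal carbon of 14 is racemic and becomes aromatic, and both E alkenes are spectators under the mild, Lewis-acid-free thermal conditions. The regioselectivity needed (acyl ortho to the new hydroxyl and para to the geranyloxy group) follows from the matched polarization of the 1,1,3-trioxygenated diene and the ynone. The chemoselectivity needed (alkyne over styryl alkene and carbonyl) follows from the higher electrophilicity and lower hindrance of the terminal ynone compared with the beta-aryl enone, which the para-silyloxy donor deactivates further.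

**Step 8**
Reactants: 16 4-O-(tert-butyldimethylsilyl)-4'-O-geranylisoliquiritigenin
Product: 17 4'-O-geranylisoliquiritigenin
Conditions: Bu4NF, AcOH, THF, 0 °C
Reagents that add atoms: none
Why: Fluoride-mediated desilylation of an aryl silyl ether is fast at 0 °C, and the acetic acid buffer should keep the 2'-hydroxychalcone from base-induced oxa-Michael closure to the flavanone while the geranyl ether and both E alkenes stay untouched.

**Compound list**
1 | 4-hydroxybenzaldehyde | O=Cc1ccc(O)cc1 | starting material
2 | 4-(tert-butyldimethylsilyloxy)benzaldehyde | O=Cc1ccc(O[Si](C)(C)C(C)(C)C)cc1 | intermediate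
3 | (triphenylphosphoranylidene)acetaldehyde | O=CC=P(c1ccccc1)(c1ccccc1)c1ccccc1 | starting material
4 | (E)-3-[4-(tert-butyldimethylsilyloxy)phenyl]prop-2-enal | O=C/C=C/c1ccc(O[Si](C)(C)C(C)(C)C)cc1 | intermediate
5 | ethynylmagnesium bromide | C#C[Mg]Br | starting material
6 | bromomagnesium alkoxide of 7 (racemic) | C#CC(O[Mg]Br)/C=C/c1ccc(O[Si](C)(C)C(C)(C)C)cc1 | intermediate (not isolated)
7 | racemic (E)-1-[4-(tert-butyldimethylsilyloxy)phenyl]pent-1-en-4-yn-3-ol | C#CC(O)/C=C/c1ccc(O[Si](C)(C)C(C)(C)C)cc1 | intermediate
8 | (E)-1-[4-(tert-butyldimethylsilyloxy)phenyl]pent-1-en-4-yn-3-one | C#CC(=O)/C=C/c1ccc(O[Si](C)(C)C(C)(C)C)cc1 | intermediate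
9 | geraniol, (2E)-3,7-dimethylocta-2,6-dien-1-ol | CC(C)=CCC/C(C)=C/CO | starting material
10 | ethyl buta-2,3-dienoate | C=C=CC(=O)OCC | starting material
11 | ethyl (2E)-3-{[(2E)-3,7-dimethylocta-2,6-dien-1-yl]oxy}but-2-enoate | CC(C)=CCC/C(C)=C/CO/C(C)=C/C(=O)OCC | intermediate
12 | lithium dienolate of 11 | CC(C)=CCC/C(C)=C/COC(=C)C=C(OCC)O[Li] | intermediate (not isolated)
13 | 1-ethoxy-3-geranyloxy-1-trimethylsilyloxybuta-1,3-diene (C1=C2 geometry unassigned, geranyl 2E) | CC(C)=CCC/C(C)=C/COC(=C)C=C(OCC)O[Si](C)(C)C | intermediate
14 | racemic (E)-1-[6-ethoxy-4-geranyloxy-6-(trimethylsilyloxy)cyclohexa-1,4-dien-1-yl]-3-[4-(tert-butyldimethylsilyloxy)phenyl]prop-2-en-1-one | CC(C)=CCC/C(C)=C/COC1=CC(OCC)(O[Si](C)(C)C)C(C(=O)/C=C/c2ccc(O[Si](C)(C)C(C)(C)C)cc2)=CC1 | intermediate (not isolated)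
15 | 4-O-(tert-butyldimethylsilyl)-2'-O-(trimethylsilyl)-4'-O-geranylisoliquiritigenin | CC(C)=CCC/C(C)=C/COc1ccc(C(=O)/C=C/c2ccc(O[Si](C)(C)C(C)(C)C)cc2)c(O[Si](C)(C)C)c1 | intermediate (not isolated)
16 | 4-O-(tert-butyldimethylsilyl)-4'-O-geranylisoliquiritigenin | CC(C)=CCC/C(C)=C/COc1ccc(C(=O)/C=C/c2ccc(O[Si](C)(C)C(C)(C)C)cc2)c(O)c1 | intermediate
17 | 4'-O-geranylisoliquiritigenin, (E)-1-[4-geranyloxy-2-hydroxyphenyl]-3-(4-hydroxyphenyl)prop-2-en-1-one | CC(C)=CCC/C(C)=C/COc1ccc(C(=O)/C=C/c2ccc(O)cc2)c(O)c1 | target

**Step count**
Total: 8 steps. Longest linear sequence: 6 steps (steps 1, 2, 3, 4, 7, 8 from 4-hydroxybenzaldehyde); the diene branch (steps 5, 6) joins at step 7.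

**Steps most likely to fail**

1. Step 7. The diene may undergo [3,3] rearrangement of its allyl vinyl ether before it is intercepted. The ketal may aromatize by loss of silanol instead of ethanol, which would leave the 2'-oxygen ethylated. The ynone may oligomerize. Fallback: ring A is bought instead of built, at the price of relying on chelation to tell the phenols apart. It sets out from geraniol 9 and aldehyde 1 and returns at the target 17. Geraniol 9 is converted with PBr3 (Et2O, 0 °C) into geranyl bromide F1. This alkylates commercial 2,4-dihydroxyacetophenone at the non-chelated 4-OH (K2CO3, acetone, reflux) to give 1-[4-(geranyloxy)-2-hydroxyphenyl]ethanone F2. Claisen–Schmidt condensation of this ketone with 4-hydroxybenzaldehyde 1 (aq KOH, EtOH, rt, then cold acidification) should deliver 17 directly.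

2. Step 6. The lithium dienolate is itself an allyl vinyl ether bearing an anion and may rearrange, or be silylated on carbon, before the diene is obtained; the diene is also moisture-sensitive. Fallback: a diene without an allyl ether is used and the geranyl group is attached after ring A exists. It sets out from ynone 8 and returns at 16. Commercial methyl 3-(trimethylsilyloxy)but-2-enoate is deprotonated (LiN(iPr)2, THF, −78 °C) to the lithium dienolate F3 and silylated (Me3SiCl) to 1-methoxy-1,3-bis(trimethylsilyloxy)buta-1,3-diene F4. Diels–Alder reaction with 8 (toluene, rt) should give the cyclohexadiene ketal F5, which loses methanol to the 2',4'-bis(trimethylsilyl) ether F6. Dilute AcOH then gives 4-O-(tert-butyldimethylsilyl)isoliquiritigenin F7. Mitsunobu etherification of its non-chelated, more acidic 4'-OH with geraniol 9 (PPh3, diisopropyl azodicarboxylate, THF, 0 °C) should give 16.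

3. Step 5. The allenoate may dimerize under amine catalysis faster than the alcohol adds, or the addition may stall. Fallback: addition–elimination on a beta-chloro enoate replaces nucleophilic catalysis on the allene. It sets out from geraniol 9 and returns at 11. Commercial ethyl but-2-ynoate is hydrochlorinated (LiCl, AcOH, 80 °C) to ethyl (Z)-3-chlorobut-2-enoate F8. Geraniol 9 is converted with NaH (THF, 0 °C) into sodium geranoxide F9, which displaces chloride from the chloro enoate at low temperature. The reversible alkoxide addition is expected to funnel the enol ether to the more stable E isomer 11.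

**Further compounds**
F1 | step 7 | geranyl bromide, (2E)-1-bromo-3,7-dimethylocta-2,6-diene | CC(C)=CCC/C(C)=C/CBr
F2 | step 7 | 1-[4-(geranyloxy)-2-hydroxyphenyl]ethanone | CC(C)=CCC/C(C)=C/COc1ccc(C(C)=O)c(O)c1
F3 | step 6 | lithium dienolate of methyl 3-(trimethylsilyloxy)but-2-enoate | C=C(O[Si](C)(C)C)C=C(OC)O[Li]
F4 | step 6 | 1-methoxy-1,3-bis(trimethylsilyloxy)buta-1,3-diene | C=C(O[Si](C)(C)C)C=C(OC)O[Si](C)(C)C
F5 | step 6 | racemic (E)-1-[6-methoxy-4,6-bis(trimethylsilyloxy)cyclohexa-1,4-dien-1-yl]-3-[4-(tert-butyldimethylsilyloxy)phenyl]prop-2-en-1-one | COC1(O[Si](C)(C)C)C=C(O[Si](C)(C)C)CC=C1C(=O)/C=C/c2ccc(O[Si](C)(C)C(C)(C)C)cc2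
F6 | step 6 | 4-O-(tert-butyldimethylsilyl)-2',4'-bis-O-(trimethylsilyl)isoliquiritigenin | C[Si](C)(C)Oc1ccc(C(=O)/C=C/c2ccc(O[Si](C)(C)C(C)(C)C)cc2)c(O[Si](C)(C)C)c1
F7 | step 6 | 4-O-(tert-butyldimethylsilyl)isoliquiritigenin | Oc1ccc(C(=O)/C=C/c2ccc(O[Si](C)(C)C(C)(C)C)cc2)c(O)c1
F8 | step 5 | ethyl (Z)-3-chlorobut-2-enoate | C/C(Cl)=C/C(=O)OCC
F9 | step 5 | sodium geranoxide | CC(C)=CCC/C(C)=C/CO[Na]
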